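**Strategy.** The route rests on the bond between pyridone C5 and C1', the tertiary carbinol carbon of the epoxycyclohexane ring. Because C1' carries a hydroxyl and sits next to the C2'–C3' oxirane, it is the carbonyl carbon of an α,β-epoxy ketone, while C5, ortho to the C4 oxygen, can be unmasked as an aryllithium from a C–Br bond. The key step adds the C5-lithiated 2,4-bis(silylethoxy)pyridine, already carrying the citronellal-derived trans-decalin as a carbinol, to an enantiopure trans-4-silyloxy-2,3-epoxycyclohexanone. One operation joins both halves and sets the tertiary carbinol, the oxirane steering attack to its anti face. Oxidation, fluoride unmasking and N-hydroxylation finish the synthesis.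

Key step: step 12

Locants used: pyridone N1, C2 (C=O), C3 (acyl), C4 (OH), C5, C6; cyclohexane C1' (on C5), C2'–C3' (oxirane), C4' (secondary carbinol), C5', C6'; decalin C1–C8a with the acyl group on C1.

Assumption: the carbinol carbon made in step 11 is carried as a mixture of both epimers, because step 13 turns it into the ketone carbon; its SMILES therefore has no descriptor at that atom. The same holds for the oxirane CH of the non-isolated epoxide 4.

Step 1
Reactants: 1 (R)-citronellal
Product: 3 (2E,4E,7R)-7,11-dimethyldodeca-2,4,10-triene, via (4Z)-triene isomer 2 (not isolated)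
Conditions: crotyltriphenylphosphonium chloride, NaN(SiMe3)2, THF, −78 °C to rt; then I2 (5 mol%), hexanes, daylight, rt
Reagents that add atoms: crotyltriphenylphosphonium chloride, C/C=C/C[P+](c1ccccc1)(c1ccccc1)c1ccccc1.[Cl-]
Why: The Wittig reaction of the semi-stabilised allylic ylide forms the C4=C5 bond as an E/Z mixture, and iodine-catalysed photoequilibration should converge the (4Z)-isomer 2 on the thermodynamically favoured (2E,4E)-diene without touching the C7 stereocentre or the trisubstituted alkene.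

Step 2
Reactants: 3 (2E,4E,7R)-7,11-dimethyldodeca-2,4,10-triene
Product: 5 (4R,6E,8E)-4-methyldeca-6,8-dienal, via trisubstituted epoxide 4 (not isolated)
Conditions: mCPBA (1.0 equiv), CH2Cl2, −20 to 0 °C; then H5IO6, THF/H2O, 0 °C
Reagents that add atoms: mCPBA, OOC(=O)c1cccc(Cl)c1
Why: Prilezhaev epoxidation with one equivalent of peracid should select the electron-rich trisubstituted C10=C11 alkene over the conjugated disubstituted diene, and periodic acid then hydrolyses the epoxide and cleaves the glycol (Malaprade-type cleavage) to the aldehyde.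

Step 3
Reactants: 5 (4R,6E,8E)-4-methyldeca-6,8-dienal
Product: 6 (2E,6R,8E,10E)-6-methyldodeca-2,8,10-trienal
Conditions: Ph3P=CHCHO (1.2 equiv), toluene, 80 °C
Reagents that add atoms: (triphenylphosphoranylidene)acetaldehyde, O=CC=P(c1ccccc1)(c1ccccc1)c1ccccc1
Why: Wittig olefination with the stabilised formyl ylide should give the (E)-enal selectively.

Step 4
Reactants: 6 (2E,6R,8E,10E)-6-methyldodeca-2,8,10-trienal
Product: 7 (1R,2R,4aS,6R,8aR)-2,6-dimethyl-1,2,4a,5,6,7,8,8a-octahydronaphthalene-1-carbaldehyde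
Conditions: Et2AlCl (0.3 equiv), CH2Cl2, −78 to −30 °C
Reagents that add atoms: none
Why: The Lewis acid-catalysed intramolecular Diels–Alder reaction should pass through the endo, chair-like transition state with the C6 methyl group equatorial, so that the citronellal-derived centre sets the trans ring fusion (C4a, C8a) while the (E,E)-diene and (E)-dienophile geometries set C1 and C2.

Step 5
Reactants: 8 2,4-difluoropyridine
Product: 9 2,4-bis[2-(trimethylsilyl)ethoxy]pyridine
Conditions: 2-(trimethylsilyl)ethanol (2.3 equiv), NaH (2.4 equiv), THF/DMF, 0 to 60 °C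
Reagents that add atoms: 2-(trimethylsilyl)ethanol, OCC[Si](C)(C)C
Why: Twofold nucleophilic aromatic substitution (SNAr) of the activated C4 and C2 fluorides by sodium 2-(trimethylsilyl)ethoxide.

Step 6
Reactants: 9 2,4-bis[2-(trimethylsilyl)ethoxy]pyridine
Product: 10 3,5-dibromo-2,4-bis[2-(trimethylsilyl)ethoxy]pyridine
Conditions: NBS (2.2 equiv), MeCN, 0 °C to rt
Reagents that add atoms: N-bromosuccinimide, O=C1CCC(=O)N1Br
Why: Electrophilic aromatic bromination occurs at C3 and C5, the only ring positions ortho or para to the two alkoxy groups.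

Step 7
Reactants: 11 1,4-dioxaspiro[4.5]dec-6-en-8-one
Product: 12 (8S)-1,4-dioxaspiro[4.5]dec-6-en-8-ol
Conditions: (R)-2-methyl-CBS-oxazaborolidine (10 mol%), catecholborane, toluene, −78 °C; aq. NaOH work-up
Reagents that add atoms: none
Why: Corey–Bakshi–Shibata reduction, in which the alkenyl arm acts as the large group, should deliver hydride to the face that gives the (8S)-allylic alcohol with the (R)-catalyst, which sets C4' of the target.

Step 8
Reactants: 12 (8S)-1,4-dioxaspiro[4.5]dec-6-en-8-ol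
Product: 13 (8S)-8-(tert-butyldimethylsilyloxy)-1,4-dioxaspiro[4.5]dec-6-ene
Conditions: TBSCl, imidazole, DMF, rt
Reagents that add atoms: tert-butyldimethylsilyl chloride, CC(C)(C)[Si](C)(C)Cl
Why: Standard imidazole-promoted silylation of the secondary allylic alcohol, with no change at the stereocentre.

Step 9
Reactants: 13 (8S)-8-(tert-butyldimethylsilyloxy)-1,4-dioxaspiro[4.5]dec-6-ene
Product: 14 (4S)-4-(tert-butyldimethylsilyloxy)cyclohex-2-en-1-one
Conditions: PPTS (cat.), acetone/H2O, 55 °C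
Reagents that add atoms: water, O
Why: Mild acid-catalysed hydrolysis of the dioxolane unmasks the enone, while the secondary silyl ether and its stereocentre should survive.

Step 10
Reactants: 14 (4S)-4-(tert-butyldimethylsilyloxy)cyclohex-2-en-1-one
Product: 15 (1R,5S,6S)-5-(tert-butyldimethylsilyloxy)-7-oxabicyclo[4.1.0]heptan-2-one
Conditions: H2O2 (30% aq.), benzyltrimethylammonium hydroxide (cat.), THF, 0 °C
Reagents that add atoms: hydrogen peroxide, OO
Why: Weitz–Scheffer nucleophilic epoxidation, in which hydroperoxide adds to C3 anti to the neighbouring C4 silyloxy group, should give the trans-epoxy ketone and so sets C2' and C3'.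

Step 11
Reactants: 10 3,5-dibromo-2,4-bis[2-(trimethylsilyl)ethoxy]pyridine; 7 (1R,2R,4aS,6R,8aR)-2,6-dimethyl-1,2,4a,5,6,7,8,8a-octahydronaphthalene-1-carbaldehyde
Product: 17 {5-bromo-2,4-bis[2-(trimethylsilyl)ethoxy]pyridin-3-yl}[(1R,2R,4aS,6R,8aR)-2,6-dimethyl-1,2,4a,5,6,7,8,8a-octahydronaphthalen-1-yl]methanol (both carbinol epimers), via 3-lithio-5-bromopyridine 16 (not isolated)
Conditions: n-BuLi (1.0 equiv), THF, −78 °C; then 7, −78 to −40 °C; aq. NH4Cl
Reagents that add atoms: none
Why: Bromine–lithium exchange should take place at C3, where the aryllithium is flanked and stabilised by two alkoxy groups, and the resulting 16 adds to the aldehyde to give the carbinol as an epimer mixture that is of no consequence.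

Step 12
Reactants: 17 bromopyridyl decalinyl carbinol; 15 (1R,5S,6S)-5-(tert-butyldimethylsilyloxy)-7-oxabicyclo[4.1.0]heptan-2-one
Product: 19 {5-[(1R,2R,5S,6S)-5-(tert-butyldimethylsilyloxy)-2-hydroxy-7-oxabicyclo[4.1.0]heptan-2-yl]-2,4-bis[2-(trimethylsilyl)ethoxy]pyridin-3-yl}[(1R,2R,4aS,6R,8aR)-2,6-dimethyl-1,2,4a,5,6,7,8,8a-octahydronaphthalen-1-yl]methanol (both carbinol epimers), via C5-lithiated lithium alkoxide 18 (not isolated)
Conditions: n-BuLi (2.1 equiv), THF, −78 °C; then 15 (1.2 equiv), −78 °C; aq. NH4Cl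
Reagents that add atoms: none
Why: The first equivalent of n-BuLi forms the lithium alkoxide and the second effects bromine–lithium exchange at C5, giving dianion 18, whose aryl carbon adds 1,2 to the ketone carbonyl of 15, the most electrophilic site of that fragment. The closest known reaction type is the addition of aryllithium reagents to 2,3-epoxycyclohexanones. No ring is closed. The new stereocentre C1' is controlled by the adjacent C2'–C3' oxirane: the nucleophile should enter anti to the oxirane C–O bond (Felkin–Anh or lithium-bridged model), which places the tertiary hydroxyl cis to the epoxide and the pyridyl group cis to the C4' silyloxy group, as the target requires. The step needs 1,2-addition to win over enolisation at C6' and over epoxide opening, which the low temperature, the hard lithium counter-ion and the unhindered ketone should secure. It also needs clean exchange at C5, which the single remaining C–Br bond guarantees, while the decalin alkene and the silyl groups are inert to n-BuLi at −78 °C.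

Step 13
Reactants: 19 coupled diol
Product: 20 {5-[(1R,2R,5S,6S)-5-(tert-butyldimethylsilyloxy)-2-hydroxy-7-oxabicyclo[4.1.0]heptan-2-yl]-2,4-bis[2-(trimethylsilyl)ethoxy]pyridin-3-yl}[(1R,2R,4aS,6R,8aR)-2,6-dimethyl-1,2,4a,5,6,7,8,8a-octahydronaphthalen-1-yl]methanone
Conditions: Dess–Martin periodinane, pyridine, CH2Cl2, 0 °C to rt
Reagents that add atoms: none
Why: Dess–Martin oxidation converts the only free secondary alcohol into the ketone and converges both carbinol epimers, while the tertiary alcohol, the silyl ether and the epoxide cannot react.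

Step 14
Reactants: 20 protected pyridyl ketone
Product: 21 3-[(1R,2R,4aS,6R,8aR)-2,6-dimethyl-1,2,4a,5,6,7,8,8a-octahydronaphthalene-1-carbonyl]-5-[(1R,2R,5S,6R)-2,5-dihydroxy-7-oxabicyclo[4.1.0]heptan-2-yl]-4-hydroxypyridin-2(1H)-one
Conditions: TBAF (6 equiv), THF, 0 °C to rt; AcOH quench
Reagents that add atoms: none
Why: Fluoride cleaves the silyl ether and triggers β-elimination of both 2-(trimethylsilyl)ethyl ethers (loss of ethylene and Me3SiF, as known for lactim-type O-silylethyl groups), unveiling the 4-hydroxy-2-pyridone and the C4' alcohol in one non-acidic operation that should spare the epoxide and the tertiary carbinol.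

Step 15
Reactants: 21 N–H pyridone
Product: 24 3-[(1R,2R,4aS,6R,8aR)-2,6-dimethyl-1,2,4a,5,6,7,8,8a-octahydronaphthalene-1-carbonyl]-5-[(1R,2R,5S,6R)-2,5-dihydroxy-7-oxabicyclo[4.1.0]heptan-2-yl]-1,4-dihydroxypyridin-2(1H)-one, via tetrakis(trimethylsilyl) derivative 22 (not isolated), via silylated pyridine N-oxide 23 (not isolated)
Conditions: N,O-bis(trimethylsilyl)acetamide, CH2Cl2, rt; then MoO(O2)2(pyridine)(HMPA), CH2Cl2, 0 °C to rt; aq. Na4EDTA
Reagents that add atoms: oxodiperoxomolybdenum(pyridine)(hexamethylphosphoric triamide), O=[Mo]12(OO1)OO2.c1ccncc1.CN(C)P(=O)(N(C)C)N(C)C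
Why: O-Silylation turns the 2-pyridone into a 2-silyloxypyridine whose nitrogen is oxidised by the peroxomolybdenum complex (the known N-hydroxylation of silylated 2-pyridones), a reagent that should leave the isolated decalin alkene alone, and aqueous work-up hydrolyses the silyl groups to give the N-hydroxypyridone.

**Compound list**

1 | (R)-citronellal, (3R)-3,7-dimethyloct-6-enal | C[C@H](CCC=C(C)C)CC=O | starting material
2 | (2E,4Z,7R)-7,11-dimethyldodeca-2,4,10-triene | C/C=C/C=C\C[C@H](C)CCC=C(C)C | intermediate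
3 | (2E,4E,7R)-7,11-dimethyldodeca-2,4,10-triene | C/C=C/C=C/C[C@H](C)CCC=C(C)C | intermediate
4 | 2,2-dimethyl-3-[(3R,5E,7E)-3-methylnona-5,7-dien-1-yl]oxirane (both oxirane epimers) | C/C=C/C=C/C[C@H](C)CCC1OC1(C)C | intermediate
5 | (4R,6E,8E)-4-methyldeca-6,8-dienal | C/C=C/C=C/C[C@H](C)CCC=O | intermediate
6 | (2E,6R,8E,10E)-6-methyldodeca-2,8,10-trienal | C/C=C/C=C/C[C@H](C)CC/C=C/C=O | intermediate
7 | (1R,2R,4aS,6R,8aR)-2,6-dimethyl-1,2,4a,5,6,7,8,8a-octahydronaphthalene-1-carbaldehyde (trans-decalin, formyl and C2 methyl cis, C6 methyl equatorial) | C[C@@H]1CC[C@H]2[C@H](C=O)[C@H](C)C=C[C@@H]2C1 | intermediate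
8 | 2,4-difluoropyridine | Fc1ccnc(F)c1 | starting material
9 | 2,4-bis[2-(trimethylsilyl)ethoxy]pyridine | C[Si](C)(C)CCOc1ccnc(OCC[Si](C)(C)C)c1 | intermediate
10 | 3,5-dibromo-2,4-bis[2-(trimethylsilyl)ethoxy]pyridine | C[Si](C)(C)CCOc1ncc(Br)c(OCC[Si](C)(C)C)c1Br | intermediate
11 | 1,4-dioxaspiro[4.5]dec-6-en-8-one | O=C1C=CC2(CC1)OCCO2 | starting material
12 | (8S)-1,4-dioxaspiro[4.5]dec-6-en-8-ol | O[C@H]1CCC2(OCCO2)C=C1 | intermediate
13 | (8S)-8-(tert-butyldimethylsilyloxy)-1,4-dioxaspiro[4.5]dec-6-ene | CC(C)(C)[Si](C)(C)O[C@H]1CCC2(OCCO2)C=C1 | intermediate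
14 | (4S)-4-(tert-butyldimethylsilyloxy)cyclohex-2-en-1-one | O=C1CC[C@H](O[Si](C)(C)C(C)(C)C)C=C1 | intermediate
15 | (1R,5S,6S)-5-(tert-butyldimethylsilyloxy)-7-oxabicyclo[4.1.0]heptan-2-one (oxirane trans to the silyloxy group) | O=C1CC[C@H](O[Si](C)(C)C(C)(C)C)[C@H]2O[C@H]21 | intermediate
16 | 5-bromo-3-lithio-2,4-bis[2-(trimethylsilyl)ethoxy]pyridine | [Li]c1c(OCC[Si](C)(C)C)ncc(Br)c1OCC[Si](C)(C)C | intermediate
17 | {5-bromo-2,4-bis[2-(trimethylsilyl)ethoxy]pyridin-3-yl}[(1R,2R,4aS,6R,8aR)-2,6-dimethyl-1,2,4a,5,6,7,8,8a-octahydronaphthalen-1-yl]methanol (both carbinol epimers) | C[C@@H]1CC[C@H]2[C@H](C(O)c3c(OCC[Si](C)(C)C)ncc(Br)c3OCC[Si](C)(C)C)[C@H](C)C=C[C@@H]2C1 | intermediate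
18 | lithium alkoxide of 17 lithiated at pyridine C5 in place of bromine | C[C@@H]1CC[C@H]2[C@H](C(O[Li])c3c(OCC[Si](C)(C)C)ncc([Li])c3OCC[Si](C)(C)C)[C@H](C)C=C[C@@H]2C1 | intermediate
19 | {5-[(1R,2R,5S,6S)-5-(tert-butyldimethylsilyloxy)-2-hydroxy-7-oxabicyclo[4.1.0]heptan-2-yl]-2,4-bis[2-(trimethylsilyl)ethoxy]pyridin-3-yl}[(1R,2R,4aS,6R,8aR)-2,6-dimethyl-1,2,4a,5,6,7,8,8a-octahydronaphthalen-1-yl]methanol (both carbinol epimers; tertiary OH cis to the oxirane, pyridyl cis to the silyloxy group) | C[C@@H]1CC[C@H]2[C@H](C(O)c3c(OCC[Si](C)(C)C)ncc([C@]4(O)CC[C@H](O[Si](C)(C)C(C)(C)C)[C@H]5O[C@H]54)c3OCC[Si](C)(C)C)[C@H](C)C=C[C@@H]2C1 | intermediate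
20 | {5-[(1R,2R,5S,6S)-5-(tert-butyldimethylsilyloxy)-2-hydroxy-7-oxabicyclo[4.1.0]heptan-2-yl]-2,4-bis[2-(trimethylsilyl)ethoxy]pyridin-3-yl}[(1R,2R,4aS,6R,8aR)-2,6-dimethyl-1,2,4a,5,6,7,8,8a-octahydronaphthalen-1-yl]methanone | C[C@@H]1CC[C@H]2[C@H](C(=O)c3c(OCC[Si](C)(C)C)ncc([C@]4(O)CC[C@H](O[Si](C)(C)C(C)(C)C)[C@H]5O[C@H]54)c3OCC[Si](C)(C)C)[C@H](C)C=C[C@@H]2C1 | intermediate
21 | 3-[(1R,2R,4aS,6R,8aR)-2,6-dimethyl-1,2,4a,5,6,7,8,8a-octahydronaphthalene-1-carbonyl]-5-[(1R,2R,5S,6R)-2,5-dihydroxy-7-oxabicyclo[4.1.0]heptan-2-yl]-4-hydroxypyridin-2(1H)-one (the N–H pyridone) | C[C@@H]1CC[C@H]2[C@H](C(=O)c3c(O)c([C@]4(O)CC[C@H](O)[C@H]5O[C@H]54)c[nH]c3=O)[C@H](C)C=C[C@@H]2C1 | intermediate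
22 | tetrakis(trimethylsilyl) derivative of 21 (2-O, 4-O, C1'-O and C4'-O silylated; 2,4-bis(silyloxy)pyridine form) | C[C@@H]1CC[C@H]2[C@H](C(=O)c3c(O[Si](C)(C)C)ncc([C@]4(O[Si](C)(C)C)CC[C@H](O[Si](C)(C)C)[C@H]5O[C@H]54)c3O[Si](C)(C)C)[C@H](C)C=C[C@@H]2C1 | intermediate
23 | pyridine N-oxide of 22 | C[C@@H]1CC[C@H]2[C@H](C(=O)c3c(O[Si](C)(C)C)[n+]([O-])cc([C@]4(O[Si](C)(C)C)CC[C@H](O[Si](C)(C)C)[C@H]5O[C@H]54)c3O[Si](C)(C)C)[C@H](C)C=C[C@@H]2C1 | intermediate
24 | 3-[(1R,2R,4aS,6R,8aR)-2,6-dimethyl-1,2,4a,5,6,7,8,8a-octahydronaphthalene-1-carbonyl]-5-[(1R,2R,5S,6R)-2,5-dihydroxy-7-oxabicyclo[4.1.0]heptan-2-yl]-1,4-dihydroxypyridin-2(1H)-one | C[C@@H]1CC[C@H]2[C@H](C(=O)c3c(O)c([C@]4(O)CC[C@H](O)[C@H]5O[C@H]54)cn(O)c3=O)[C@H](C)C=C[C@@H]2C1 | target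

**Total step count:** 15

**Longest linear sequence:** 9 steps (steps 1–4, then 11–15, from 1 to 24).

**Steps most likely to fail**

Step 15. The N-oxidation may stall at the hindered, weakly nucleophilic silyloxypyridine nitrogen, and on prolonged exposure the peroxo reagent may epoxidise the C3=C4 decalin alkene or degrade the epoxy diol. The fallback carries the N–O bond from the start as a pyridine N-oxide made before any alkene is present; it sets out from 9 and comes back at 24. Oxidation of 9 with mCPBA (CH2Cl2, rt) would give 2,4-bis[2-(trimethylsilyl)ethoxy]pyridine 1-oxide F1, and NBS (2.2 equiv, MeCN) would give 3,5-dibromo-2,4-bis[2-(trimethylsilyl)ethoxy]pyridine 1-oxide F2. Bromine–magnesium exchange at C3 with iPrMgCl·LiCl (THF, −40 °C), a known way to metalate bromopyridine N-oxides, and addition to 7 would give the N-oxide carbinol F3. A second exchange at C5 (iPrMgCl·LiCl, 2.2 equiv) and addition to 15 in the presence of LaCl3·2LiCl would give the N-oxide adduct F4, and Dess–Martin oxidation the N-oxide ketone F5. TBAF then removes the three silicon groups; the 2-(silylethoxy)pyridine N-oxide collapses directly to the N-hydroxypyridone 24.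

Step 12. The hindered, strongly basic dianion may enolise the epoxy ketone at C6' instead of adding, and facial selectivity at C1' may erode with so large a nucleophile. The fallback reverses the order of the two fragment unions so that a small, non-basic-alkoxide nucleophile meets the epoxy ketone first; it sets out from 9 and comes back at 19. Monobromination of 9 (NBS, 1.0 equiv, MeCN, 0 °C; expected at C5, para to the C2 alkoxy group) would give 5-bromo-2,4-bis[2-(trimethylsilyl)ethoxy]pyridine F6. Bromine–lithium exchange (n-BuLi, THF, −78 °C), transmetalation with CeCl3 and addition to 15 would give (1R,2R,5S,6S)-5-(tert-butyldimethylsilyloxy)-2-{4,6-bis[2-(trimethylsilyl)ethoxy]pyridin-3-yl}-7-oxabicyclo[4.1.0]heptan-2-ol F7. Treatment of F7 with n-BuLi (2.2 equiv, THF, −78 to −30 °C) forms the alkoxide and lithiates C3 between the two alkoxy groups (directed ortho-metalation); addition of 7 then gives 19.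

Step 11. The bromine–lithium exchange may fail to discriminate between C3 and C5, or the lithiated bromopyridine may undergo halogen migration before the hindered, enolisable aldehyde is captured. The fallback introduces the bromine only after the decalin is attached; it sets out from 9 and comes back at 17. Directed ortho-lithiation of 9 at C3 (n-BuLi, THF, −78 to −20 °C) and addition to 7 would give {2,4-bis[2-(trimethylsilyl)ethoxy]pyridin-3-yl}[(1R,2R,4aS,6R,8aR)-2,6-dimethyl-1,2,4a,5,6,7,8,8a-octahydronaphthalen-1-yl]methanol F8. Electrophilic bromination of the electron-rich pyridine at its only free activated position, C5 (NBS, 1.0 equiv, MeCN, 0 °C), then gives 17.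

**Further compounds**

F1 | step 15 | 2,4-bis[2-(trimethylsilyl)ethoxy]pyridine 1-oxide | C[Si](C)(C)CCOc1cc[n+]([O-])c(OCC[Si](C)(C)C)c1
F2 | step 15 | 3,5-dibromo-2,4-bis[2-(trimethylsilyl)ethoxy]pyridine 1-oxide | C[Si](C)(C)CCOc1c(Br)c[n+]([O-])c(OCC[Si](C)(C)C)c1Br
F3 | step 15 | pyridine 1-oxide of carbinol 17 (both carbinol epimers) | C[C@@H]1CC[C@H]2[C@H](C(O)c3c(OCC[Si](C)(C)C)[n+]([O-])cc(Br)c3OCC[Si](C)(C)C)[C@H](C)C=C[C@@H]2C1
F4 | step 15 | pyridine 1-oxide of adduct 19 (both carbinol epimers) | C[C@@H]1CC[C@H]2[C@H](C(O)c3c(OCC[Si](C)(C)C)[n+]([O-])cc([C@]4(O)CC[C@H](O[Si](C)(C)C(C)(C)C)[C@H]5O[C@H]54)c3OCC[Si](C)(C)C)[C@H](C)C=C[C@@H]2C1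
F5 | step 15 | pyridine 1-oxide of ketone 20 | C[C@@H]1CC[C@H]2[C@H](C(=O)c3c(OCC[Si](C)(C)C)[n+]([O-])cc([C@]4(O)CC[C@H](O[Si](C)(C)C(C)(C)C)[C@H]5O[C@H]54)c3OCC[Si](C)(C)C)[C@H](C)C=C[C@@H]2C1
F6 | step 12 | 5-bromo-2,4-bis[2-(trimethylsilyl)ethoxy]pyridine | C[Si](C)(C)CCOc1cc(OCC[Si](C)(C)C)c(Br)cn1
F7 | step 12 | (1R,2R,5S,6S)-5-(tert-butyldimethylsilyloxy)-2-{4,6-bis[2-(trimethylsilyl)ethoxy]pyridin-3-yl}-7-oxabicyclo[4.1.0]heptan-2-ol | C[Si](C)(C)CCOc1cc(OCC[Si](C)(C)C)c([C@]2(O)CC[C@H](O[Si](C)(C)C(C)(C)C)[C@H]3O[C@H]32)cn1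
F8 | step 11 | {2,4-bis[2-(trimethylsilyl)ethoxy]pyridin-3-yl}[(1R,2R,4aS,6R,8aR)-2,6-dimethyl-1,2,4a,5,6,7,8,8a-octahydronaphthalen-1-yl]methanol (both carbinol epimers) | C[C@@H]1CC[C@H]2[C@H](C(O)c3c(OCC[Si](C)(C)C)nccc3OCC[Si](C)(C)C)[C@H](C)C=C[C@@H]2C1
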